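**Retrosynthetic overview**

1. Numbering: ring A = C1–C5 and C10 (C4 carries the exocyclic CH2), ring B = C5–C10 (Me on C5, C8 and C9; ArCH2 on C9; H on C10). Target ⇐ MOM removal ⇐ ortho-lithiation/carboxylation of the arene ⇐ Wittig methylenation of a C4 ketone ⇐ trans-decalone.
2. trans-Decalone ⇐ HAT hydrogenation of the C1=C10 alkene of a bicyclic β,γ-enone, with hydrogen delivered to C10 on the face opposite the C5 and C9 methyl groups.
3. Key disconnection C5–C6, closing ring B: intramolecular α-alkylation of the extended dienolate of a ring-A enone (C4=O, C5=C10) by a C6 tosylate.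
4. Enabling feature: the C4 methylene carbon next to quaternary C5 can be a carbonyl, which makes C5 the α-carbon of the dienolate C4(O)=C5–C10=C1; C9 is quaternary, so ring-A C1 holds the only γ-hydrogens, and the shift of the double bond to C1=C10 keeps C10 planar until its hydrogen can be set trans.
5. Precursor ⇐ ring A annulated (Grignard addition, alkyne hydration, aldol condensation) onto C10, the carbonyl carbon of a δ-lactone; this temporary lactone ring (C6–C10 plus O), made from a chiral-pool hemiester, relays C8 to quaternary C9 through two enolate alkylations. Ring order: lactone (temporary), ring A, ring B.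

Key step: step 10

Assumption: the (R)-enantiomer of methyl hydrogen 3-methylglutarate is taken as the commercial form; with the (S)-form, borane reduction of the acid group in place of LiBH4 reduction of the ester group leads to the same (S)-lactone 6.

**Route**

Step 1
Reactants: 1 2,3,4-trihydroxybenzaldehyde
Product: 2 2,3,4-tris(methoxymethoxy)benzaldehyde
Conditions: NaH, MOMCl, DMF, 0 °C to rt
Reagents that add atoms: chloromethyl methyl ether (MOMCl), COCCl
Why: Williamson ether synthesis on the three phenoxides should give the tris-MOM ether, a protecting group that is stable to the bases, organometallics and radicals used later and serves as ortho-director in step 13.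

Step 2
Reactants: 2 2,3,4-tris(methoxymethoxy)benzaldehyde
Product: 3 [2,3,4-tris(methoxymethoxy)phenyl]methanol
Conditions: NaBH4, MeOH, 0 °C
Reagents that add atoms: none
Why: Borohydride reduction of the aryl aldehyde should give the benzylic alcohol without touching the acetal-type MOM groups.

Step 3
Reactants: 3 [2,3,4-tris(methoxymethoxy)phenyl]methanol
Product: 4 1-(bromomethyl)-2,3,4-tris(methoxymethoxy)benzene
Conditions: CBr4, PPh3, CH2Cl2, 0 °C; used at once
Reagents that add atoms: carbon tetrabromide, BrC(Br)(Br)Br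
Why: The Appel reaction converts the benzylic alcohol into the bromide under neutral conditions that spare the MOM ethers; the electron-rich bromide is not stored.

Step 4
Reactants: 5 (R)-5-methoxy-3-methyl-5-oxopentanoic acid (methyl hydrogen (R)-3-methylglutarate)
Product: 6 (S)-4-methyltetrahydro-2H-pyran-2-one
Conditions: LiBH4, THF, 0 °C to rt; then 2 M HCl, rt
Reagents that add atoms: none
Why: Chemoselective hydride reduction of the ester in the presence of the lithium carboxylate, followed by acid-promoted lactonisation, should give the δ-lactone; the stereocentre is not touched, and because the former ester end becomes the CH2O end the (R)-hemiester maps onto the (S)-lactone.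

Step 5
Reactants: 6 (S)-4-methyltetrahydro-2H-pyran-2-one
Product: 7 (3R,4S)-3,4-dimethyltetrahydro-2H-pyran-2-one
Conditions: LiN(i-Pr)2 (LDA), THF, −78 °C; MeI, −78 to −40 °C
Reagents that add atoms: iodomethane, CI
Why: Lactone enolate alkylation should place the methyl group mainly trans to the C4 methyl; this centre is enolised again in step 6, so its configuration is not critical.

Step 6
Reactants: 7 (3R,4S)-3,4-dimethyltetrahydro-2H-pyran-2-one; 4 1-(bromomethyl)-2,3,4-tris(methoxymethoxy)benzene
Product: 8 (3R,4S)-3,4-dimethyl-3-[2,3,4-tris(methoxymethoxy)benzyl]tetrahydro-2H-pyran-2-one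
Conditions: LiN(i-Pr)2 (LDA), THF, −78 °C; then 4, DMPU, −78 to −20 °C
Reagents that add atoms: none
Why: Alkylation of the tetrasubstituted lactone enolate: the C4 methyl, held pseudoaxial by A(1,2) strain with the enolate methyl, shields one face, so the benzylic bromide should enter anti to it and set the quaternary carbon (future C9) with the benzyl group trans and the methyl group cis to the C4 methyl (1,2-induction in a cyclic enolate).

Step 7
Reactants: 8 (3R,4S)-3,4-dimethyl-3-[2,3,4-tris(methoxymethoxy)benzyl]tetrahydro-2H-pyran-2-one; 9 6-chloro-2-hexyne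
Product: 11 (3R,4S)-2-(hex-4-yn-1-yl)-3,4-dimethyl-3-[2,3,4-tris(methoxymethoxy)benzyl]tetrahydro-2H-pyran-2-ol (lactol of the δ-hydroxy ynone; C2 epimers), via hex-4-yn-1-ylmagnesium chloride 10 (not isolated)
Conditions: 9, Mg, THF, reflux; then 8, THF, −40 to 0 °C; H2O
Reagents that add atoms: none
Why: Grignard mono-addition to a lactone that cannot be enolised: the hindered magnesium lactolate should resist a second addition and give, on work-up, the δ-hydroxy ketone held as its lactol, so that the former lactone carbonyl becomes C10 carrying the C1–C5 chain.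

Step 8
Reactants: 11 (3R,4S)-2-(hex-4-yn-1-yl)-3,4-dimethyl-3-[2,3,4-tris(methoxymethoxy)benzyl]tetrahydro-2H-pyran-2-ol
Product: 13 3-{(2R,3S)-5-hydroxy-2,3-dimethyl-1-[2,3,4-tris(methoxymethoxy)phenyl]pentan-2-yl}-2-methylcyclohex-2-en-1-one, via hydroxy diketone 12 (not isolated)
Conditions: Ph3PAuNTf2 (cat.), H2O, 1,4-dioxane, 60 °C; then KOH, MeOH, 65 °C
Reagents that add atoms: water, O
Why: Gold-catalysed alkyne hydration guided by the C10 oxygen (6-exo-dig attack on the nearer alkyne carbon) should place the new carbonyl at C4, and the resulting 1,5-diketone then undergoes base-mediated intramolecular aldol condensation (the ring-closing half of a Robinson annulation), in which only attack of C5 on C10 gives a six-membered ring, to form ring A as the tetrasubstituted enone.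

Step 9
Reactants: 13 3-{(2R,3S)-5-hydroxy-2,3-dimethyl-1-[2,3,4-tris(methoxymethoxy)phenyl]pentan-2-yl}-2-methylcyclohex-2-en-1-one
Product: 14 (3S,4R)-3,4-dimethyl-4-(2-methyl-3-oxocyclohex-1-en-1-yl)-5-[2,3,4-tris(methoxymethoxy)phenyl]pentyl 4-methylbenzenesulfonate
Conditions: TsCl, Et3N, DMAP (cat.), CH2Cl2, 0 °C to rt
Reagents that add atoms: p-toluenesulfonyl chloride, Cc1ccc(cc1)S(Cl)(=O)=O
Why: Sulfonylation of the primary alcohol installs the C6 leaving group only after the C10 ketone has become the enone, so that no simple C1 enolate can cyclise onto C6.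

Step 10
Reactants: 14 (3S,4R)-3,4-dimethyl-4-(2-methyl-3-oxocyclohex-1-en-1-yl)-5-[2,3,4-tris(methoxymethoxy)phenyl]pentyl 4-methylbenzenesulfonate
Product: 16 (5R,6S,8aS)-5,6,8a-trimethyl-5-[2,3,4-tris(methoxymethoxy)benzyl]-3,5,6,7,8,8a-hexahydronaphthalen-1(2H)-one (C4 ketone and C1=C10 alkene in the overview numbering), via potassium dienolate 15 (not isolated)
Conditions: KOt-Bu, t-BuOH/THF, high dilution, rt to 50 °C
Reagents that add atoms: none
Why: KOt-Bu reversibly removes a γ-hydrogen at C1 (the only γ-CH, since C9 is quaternary) to give the extended potassium dienolate C4(O–)=C5(Me)–C10=C1, whose α-carbon C5 displaces the primary tosylate at C6 in an intramolecular SN2 alkylation. The closest known reaction type is the deconjugative α-alkylation of cyclohexenone dienolates, as in the α,α-dialkylation of steroidal 4-en-3-ones and in angular-methyl-forming cyclisations of 3-(ω-haloalkyl)-2-methylcyclohexenones. Ring B closes in the 6-exo-tet mode with the reacting enolate double bond exocyclic to the new ring (6-enolexo). The new quaternary stereocentre C5 is controlled by the preset C8 and C9 centres: in the chair-like transition state the C8 methyl and the C9 benzyl group are equatorial and the C9 methyl axial, so C6 should reach the face of C5 that leaves the C5 methyl syn to the C9 methyl. The step needs α- over γ-C-alkylation (α carries the highest charge density in metal dienolates, and only α-attack releases the A(1,3) strain between the C5 methyl and the C9 substituents), C- over O-alkylation and α- over α′-alkylation (both alternatives would demand an eight-membered ring), and substitution over E2 (primary tosylate, intramolecular delivery, high dilution). The double bond is left at C1=C10, so the ring-fusion hydrogen at C10 can be delivered afterwards anti to the two axial methyl groups.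

Step 11
Reactants: 16 (5R,6S,8aS)-5,6,8a-trimethyl-5-[2,3,4-tris(methoxymethoxy)benzyl]-3,5,6,7,8,8a-hexahydronaphthalen-1(2H)-one
Product: 17 (4aS,5R,6S,8aS)-5,6,8a-trimethyl-5-[2,3,4-tris(methoxymethoxy)benzyl]octahydronaphthalen-1(2H)-one
Conditions: Mn(dpm)3 (cat.; dpm = 2,2,6,6-tetramethylheptane-3,5-dionate), PhSiH3, t-BuOOH, i-PrOH, rt
Reagents that add atoms: none
Why: MHAT hydrogenation (Mukaiyama-type hydrogen-atom transfer from a manganese hydride): hydrogen-atom transfer to C1 gives the tertiary C10 radical, which should take up its hydrogen axially on the face opposite the two flanking axial methyl groups on C5 and C9, setting C10 as the trans ring fusion.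

Step 12
Reactants: 17 (4aS,5R,6S,8aS)-5,6,8a-trimethyl-5-[2,3,4-tris(methoxymethoxy)benzyl]octahydronaphthalen-1(2H)-one
Product: 18 1-{[(1R,2S,4aS,8aS)-1,2,4a-trimethyl-5-methylidenedecahydronaphthalen-1-yl]methyl}-2,3,4-tris(methoxymethoxy)benzene
Conditions: Ph3PCH3Br, KOt-Bu, toluene, 90 °C
Reagents that add atoms: methyltriphenylphosphonium bromide, C[P+](c1ccccc1)(c1ccccc1)c1ccccc1.[Br-]
Why: Wittig methylenation with excess ylide at elevated temperature is the established way to turn a ketone flanked by a quaternary carbon into the exocyclic methylene, and no epimerisable centre is adjacent.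

Step 13
Reactants: 18 1-{[(1R,2S,4aS,8aS)-1,2,4a-trimethyl-5-methylidenedecahydronaphthalen-1-yl]methyl}-2,3,4-tris(methoxymethoxy)benzene
Product: 20 methyl 5-{[(1R,2S,4aS,8aS)-1,2,4a-trimethyl-5-methylidenedecahydronaphthalen-1-yl]methyl}-2,3,4-tris(methoxymethoxy)benzoate, via aryllithium 19 (not isolated)
Conditions: n-BuLi, TMEDA, THF, −78 to 0 °C; then ClCO2Me, −78 °C
Reagents that add atoms: methyl chloroformate, COC(Cl)=O
Why: Directed ortho-metalation: the only ring hydrogen ortho to a MOM ether should be removed, and trapping of the aryllithium with the chloroformate installs the methyl ester at the required position.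

Step 14
Reactants: 20 methyl 5-{[(1R,2S,4aS,8aS)-1,2,4a-trimethyl-5-methylidenedecahydronaphthalen-1-yl]methyl}-2,3,4-tris(methoxymethoxy)benzoate
Product: 21 methyl 2,3,4-trihydroxy-5-{[(1R,2S,4aS,8aS)-1,2,4a-trimethyl-5-methylidenedecahydronaphthalen-1-yl]methyl}benzoate (CNP0162211.1)
Conditions: HCl (cat.), MeOH, 0 °C to rt
Reagents that add atoms: none
Why: Acid-catalysed transacetalisation to methanol removes the three MOM groups as dimethoxymethane; methanol matches the methyl ester, and brief exposure to dilute acid at or below rt should spare the exocyclic alkene.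

**Compound list**

1 | 2,3,4-trihydroxybenzaldehyde | O=Cc1ccc(O)c(O)c1O | starting material
2 | 2,3,4-tris(methoxymethoxy)benzaldehyde | O=Cc1ccc(OCOC)c(OCOC)c1OCOC | intermediate
3 | [2,3,4-tris(methoxymethoxy)phenyl]methanol | OCc1ccc(OCOC)c(OCOC)c1OCOC | intermediate
4 | 1-(bromomethyl)-2,3,4-tris(methoxymethoxy)benzene | BrCc1ccc(OCOC)c(OCOC)c1OCOC | intermediate
5 | (R)-5-methoxy-3-methyl-5-oxopentanoic acid | OC(=O)C[C@@H](C)CC(=O)OC | starting material
6 | (S)-4-methyltetrahydro-2H-pyran-2-one | O=C1C[C@@H](C)CCO1 | intermediate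
7 | (3R,4S)-3,4-dimethyltetrahydro-2H-pyran-2-one | O=C1OCC[C@H](C)[C@H]1C | intermediate
8 | (3R,4S)-3,4-dimethyl-3-[2,3,4-tris(methoxymethoxy)benzyl]tetrahydro-2H-pyran-2-one | O=C1OCC[C@H](C)[C@@]1(C)Cc1ccc(OCOC)c(OCOC)c1OCOC | intermediate
9 | 6-chloro-2-hexyne | CC#CCCCCl | starting material
10 | hex-4-yn-1-ylmagnesium chloride | CC#CCCC[Mg]Cl | intermediate
11 | (3R,4S)-2-(hex-4-yn-1-yl)-3,4-dimethyl-3-[2,3,4-tris(methoxymethoxy)benzyl]tetrahydro-2H-pyran-2-ol (lactol, C2 epimers) | CC#CCCCC1(O)OCC[C@H](C)[C@@]1(C)Cc1ccc(OCOC)c(OCOC)c1OCOC | intermediate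
12 | (8R,9S)-11-hydroxy-8,9-dimethyl-8-[2,3,4-tris(methoxymethoxy)benzyl]undecane-3,7-dione (open form of its C7 lactol) | CCC(=O)CCCC(=O)[C@](C)(Cc1ccc(OCOC)c(OCOC)c1OCOC)[C@@H](C)CCO | intermediate
13 | 3-{(2R,3S)-5-hydroxy-2,3-dimethyl-1-[2,3,4-tris(methoxymethoxy)phenyl]pentan-2-yl}-2-methylcyclohex-2-en-1-one | CC1=C(CCCC1=O)[C@](C)(Cc1ccc(OCOC)c(OCOC)c1OCOC)[C@@H](C)CCO | intermediate
14 | (3S,4R)-3,4-dimethyl-4-(2-methyl-3-oxocyclohex-1-en-1-yl)-5-[2,3,4-tris(methoxymethoxy)phenyl]pentyl 4-methylbenzenesulfonate | CC1=C(CCCC1=O)[C@](C)(Cc1ccc(OCOC)c(OCOC)c1OCOC)[C@@H](C)CCOS(=O)(=O)c1ccc(C)cc1 | intermediate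
15 | potassium dienolate of 14 (C4(O–)=C5–C10=C1) | [K+].[O-]C1=C(C)C(=CCC1)[C@](C)(Cc1ccc(OCOC)c(OCOC)c1OCOC)[C@@H](C)CCOS(=O)(=O)c1ccc(C)cc1 | intermediate
16 | (5R,6S,8aS)-5,6,8a-trimethyl-5-[2,3,4-tris(methoxymethoxy)benzyl]-3,5,6,7,8,8a-hexahydronaphthalen-1(2H)-one | O=C1CCC=C2[C@](C)(Cc3ccc(OCOC)c(OCOC)c3OCOC)[C@@H](C)CC[C@]12C | intermediate
17 | (4aS,5R,6S,8aS)-5,6,8a-trimethyl-5-[2,3,4-tris(methoxymethoxy)benzyl]octahydronaphthalen-1(2H)-one | O=C1CCC[C@H]2[C@](C)(Cc3ccc(OCOC)c(OCOC)c3OCOC)[C@@H](C)CC[C@]12C | intermediate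
18 | 1-{[(1R,2S,4aS,8aS)-1,2,4a-trimethyl-5-methylidenedecahydronaphthalen-1-yl]methyl}-2,3,4-tris(methoxymethoxy)benzene | C=C1CCC[C@H]2[C@](C)(Cc3ccc(OCOC)c(OCOC)c3OCOC)[C@@H](C)CC[C@]12C | intermediate
19 | aryllithium of 18 (Li ortho to the C4′ MOM ether) | C=C1CCC[C@H]2[C@](C)(Cc3cc([Li])c(OCOC)c(OCOC)c3OCOC)[C@@H](C)CC[C@]12C | intermediate
20 | methyl 5-{[(1R,2S,4aS,8aS)-1,2,4a-trimethyl-5-methylidenedecahydronaphthalen-1-yl]methyl}-2,3,4-tris(methoxymethoxy)benzoate | C=C1CCC[C@H]2[C@](C)(Cc3cc(C(=O)OC)c(OCOC)c(OCOC)c3OCOC)[C@@H](C)CC[C@]12C | intermediate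
21 | methyl 2,3,4-trihydroxy-5-{[(1R,2S,4aS,8aS)-1,2,4a-trimethyl-5-methylidenedecahydronaphthalen-1-yl]methyl}benzoate | C=C1CCC[C@H]2[C@](C)(Cc3cc(C(=O)OC)c(O)c(O)c3O)[C@@H](C)CC[C@]12C | target

**Summary**

Total step count: 14. Longest linear sequence: 12 steps (steps 1–3, then 6–14, from 2,3,4-trihydroxybenzaldehyde); the lactone branch from 5 is 11 steps.

Steps most likely to fail:

Step 10 (key step). What may go wrong: alkylation at the γ-carbon C1 instead of C5, base-induced E2 loss of the tosylate, or attack on the wrong face of C5. Fallback, setting out from 13: the alcohol is converted into the primary iodide F1 (I2, PPh3, imidazole, CH2Cl2). F1 is silylated under equilibrating conditions (Me3SiCl, NaI, Et3N, MeCN) to the extended trimethylsilyl dienol ether F2, an isolable compound whose regiochemistry can be confirmed before the ring is closed. F2 is then cyclised by fluoride-triggered desilylative alkylation (tris(dimethylamino)sulfonium difluorotrimethylsilicate, THF, −40 °C to rt), a non-basic variant of enolate alkylation in which the free dienolate reacts at its α-carbon and no alkoxide is present to eliminate the halide. This gives 16, where the route is rejoined.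

Step 8. What may go wrong: the aldol addition stalls because the C10 carbonyl is tied up as the lactol with the C6 hydroxyl and is flanked by quaternary C9, or the free alkoxide adds back to the strained enone. Fallback, setting out from 11: silylation (t-BuMe2SiCl, imidazole, DMF) traps the open-chain hydroxy ketone as the open-chain silyl ether F3. Gold-catalysed hydration as in step 8 gives the silyl-protected 1,5-diketone F4. F4 is closed by enamine catalysis (pyrrolidine, AcOH, toluene, reflux with water removal), a Hajos–Parrish-type aldol condensation known to work on carbonyls next to quaternary carbons, to give the silyl-protected enone F5. Bu4NF in THF then returns 13.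

Step 11. What may go wrong: slow hydrogen-atom transfer to the hindered alkene, a 1,2-acyl shift of the intermediate radical (the C10 radical sits β to the C4 carbonyl), or delivery of hydrogen to the methyl-bearing face, which would give the cis-decalin. Fallback, setting out from 16: the ketone is first reduced (NaBH4, MeOH) to the C4 alcohol F6, whose configuration at C4 is of no consequence. This removes the β-keto radical pathway and the electron-poor carbonyl next to the reacting centre. F6 is hydrogenated under the HAT conditions of step 11 to the saturated alcohol F7, and oxidation with Dess–Martin periodinane (CH2Cl2, rt) gives the ketone 17, where the route is rejoined.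

**Further compounds**

F1 | step 10 | 3-{(2R,3S)-5-iodo-2,3-dimethyl-1-[2,3,4-tris(methoxymethoxy)phenyl]pentan-2-yl}-2-methylcyclohex-2-en-1-one | CC1=C(CCCC1=O)[C@](C)(Cc1ccc(OCOC)c(OCOC)c1OCOC)[C@@H](C)CCI
F2 | step 10 | trimethylsilyl dienol ether of F1 (C4(OSiMe3)=C5–C10=C1) | C[Si](C)(C)OC1=C(C)C(=CCC1)[C@](C)(Cc1ccc(OCOC)c(OCOC)c1OCOC)[C@@H](C)CCI
F3 | step 8 | (3S,4R)-1-[tert-butyl(dimethyl)silyloxy]-3,4-dimethyl-4-[2,3,4-tris(methoxymethoxy)benzyl]undec-9-yn-5-one | CC#CCCCC(=O)[C@](C)(Cc1ccc(OCOC)c(OCOC)c1OCOC)[C@@H](C)CCO[Si](C)(C)C(C)(C)C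
F4 | step 8 | (8R,9S)-11-[tert-butyl(dimethyl)silyloxy]-8,9-dimethyl-8-[2,3,4-tris(methoxymethoxy)benzyl]undecane-3,7-dione | CCC(=O)CCCC(=O)[C@](C)(Cc1ccc(OCOC)c(OCOC)c1OCOC)[C@@H](C)CCO[Si](C)(C)C(C)(C)C
F5 | step 8 | tert-butyldimethylsilyl ether of 13 | CC1=C(CCCC1=O)[C@](C)(Cc1ccc(OCOC)c(OCOC)c1OCOC)[C@@H](C)CCO[Si](C)(C)C(C)(C)C
F6 | step 11 | (5R,6S,8aS)-5,6,8a-trimethyl-5-[2,3,4-tris(methoxymethoxy)benzyl]-1,2,3,5,6,7,8,8a-octahydronaphthalen-1-ol (C1 epimers) | OC1CCC=C2[C@](C)(Cc3ccc(OCOC)c(OCOC)c3OCOC)[C@@H](C)CC[C@]12C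
F7 | step 11 | (4aS,5R,6S,8aS)-5,6,8a-trimethyl-5-[2,3,4-tris(methoxymethoxy)benzyl]decahydronaphthalen-1-ol (C1 epimers) | OC1CCC[C@H]2[C@](C)(Cc3ccc(OCOC)c(OCOC)c3OCOC)[C@@H](C)CC[C@]12C
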